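## The problem

The target is an achiral flavone, so there is no stereocentre to set; the whole difficulty is regiochemical. Ring A has no free carbon: C5 and C7 carry hydroxyls, C6 and C8 methoxyls, C8a the ring oxygen O1 and C4a the C4 carbonyl. Ring B (C1' to C6') adds a 2',4'-dihydroxy-5'-methoxy pattern, so four hydroxyls and four methoxyls, the C3 methoxyl included, must each end on the right oxygen. Ring C joins the arenes through C4–C4a, C2–C1' and O1–C8a and bears the C3 methoxyl, which most flavone-forming reactions do not deliver. The oxidative cyclisation of a 2'-hydroxychalcone is unreliable here, because a chalcone with a substituent ortho to the carbonyl on ring A (the future C5 oxygen) tends to give aurones. The free polyphenols on the way are oxidation-prone, and an aryl halide cannot be carried through a hydrogenolysis, which fixes the order of events. The enabling feature is the local symmetry of ring A: read from C4a, the substituents run O(C5)/O1(C8a), OMe(C6)/OMe(C8), OH(C7), so the ring A synthon is a C2v-symmetric 2,4-dimethoxyphloroglucinol with one free carbon. C4 is a lone carbonyl carbon between C4a and C3, so it can be carbon monoxide inserted between an iodinated phloroglucinol and a ring B acetylene, and either of the two equivalent oxygens beside the iodine closes ring C to the same flavone.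

## Retrosynthesis

**Protecting groups.** The four O–benzyl bonds of 18 are cut last, so that target 19 comes from a single hydrogenolysis. Benzyl is the only protecting group in the endgame, which keeps "hydroxyl in the target" and "methoxyl in the target" distinguishable by one rule. The forward step must spare the C2=C3 bond and the aryl methyl ethers.

**C3 methoxyl.** The O–CH3 bond at C3 of 18 and then the C3–O bond of flavonol 17 are cut, leading to the 3-unsubstituted flavone 14. The alternative of bringing the C3 oxygen in with the alkyne is closed, because the carbonylative coupling needs a terminal alkyne. Of the late oxygenations, C3 lithiation, borylation and oxidation is the one that leaves the electron-rich arenes alone. It requires that no acidic hydroxyl remains, so 14 is the 5,7-dibenzyl ether of 13 (two O–benzyl bonds cut).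

**Key disconnection.** In 13 the bonds C4a–C4, C4–C3 and O1–C2 are cut together. This gives three components: the ring A aryl iodide 6, carbon monoxide 10 and the ring B alkyne 9. Against an acylation/rearrangement route, this cut needs no differentiated ring A ketone, and against a chalcone route it cannot give an aurone if the closure is amine-mediated. The ring A component is the triacetate 6 rather than the free iodotriol 5: a free iodophloroglucinol can tautomerise, lose iodine and oxidise, whereas aryl acetates are stable, speed up oxidative addition and are removed by the amine in the same flask. The forward reaction must insert CO before alkynyl transfer and close 6-endo.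

**Ring A piece.** In 6 the three O–acetyl bonds and the C–I bond are cut, leading through 5 to 2,4-dimethoxybenzene-1,3,5-triol 4. Iodine can only enter the one free carbon. The three O–benzyl bonds of 3 are then cut (4 from 3), and the two C–OMe bonds are traced to the C–Br bonds of dibromide 2, which comes from commercial 1,3,5-tris(benzyloxy)benzene 1. The phloroglucinol oxygens stay hydroxyl-type and the two introduced oxygens are methoxyl from the outset, so no selective methylation is ever needed. The forward sequence asks for a clean double bromination and a double copper-mediated methoxylation.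

**Ring B piece.** The alkyne carbon of 9 is cut back to the aldehyde 8 (one-carbon homologation), and the two O–benzyl bonds to commercial 2,4-dihydroxy-5-methoxybenzaldehyde 7. This aldehyde already holds the full ring B oxygen pattern, so ring B costs two steps and no aromatic substitution of uncertain regiochemistry.

## Roads not taken

**Alternative 1:** Ring A is built de novo by a polyketide-type Claisen cyclisation. The cut is C4a–C8a: the C6 methylene of the triketo ester A2 (methyl 2,4,8-trimethoxy-3,5,7-trioxooctanoate) attacks its own ester carbonyl, and aromatisation gives the acylphloroglucinol A1.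
- Merits: all five ring A oxygens arrive in the right place, with methoxyl and hydroxyl distinguished by their origin. A1 already carries the C3 methoxyl as an ω-methoxy ketone, so an Allan–Robinson closure with a ring B aroyl donor would give the 3-methoxyflavone directly. In that respect it is better than the chosen plan, which spends steps 8 to 10 on the C3 oxygen.
- Weak points: A2 is a labile poly-β-carbonyl chain with two α-methoxy groups, and its assembly needs several iterative condensations. Its cyclisation must choose the C6-to-C1 Claisen mode over aldol closure and over lactonisation to a hydroxypyrone, with no substituent steering that choice. The following high-temperature acylation of a free trihydroxy ketone is also not selective by design.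
- Comparison: the chosen plan sets a catalytic annulation of a known reaction type, and a ring A component reached in four steps from a symmetric ether, against this shorter endgame.

**Alternative 2:** Ring A is annulated onto a finished γ-pyrone by a Hauser–Kraus reaction. The cuts are C8–C8a and C5–C4a: the lithiated sulfonylbutenolide A4 adds to C6 of the 2-aryl-3-methoxypyranone A5, the enolate closes onto the lactone carbonyl and loss of sulfinate gives the 5,8-dihydroxyflavone A3.
- Merits: ring C, the C3 methoxyl and ring B are in place before ring A is made. A3 arrives with its ring A oxygens differentiated; the 8-hydroxyl should methylate selectively beside the chelated 5-hydroxyl, and hydrogenolysis would then finish. This endgame is shorter than that of the chosen plan.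
- Weak points: the annulation is established for benzo-fused sulfonyl lactones, and a simple dioxygenated butenolide donor is a much less stabilised anion. The C5=C6 bond of a 4-pyranone is a vinylogous ester and a poor Michael acceptor. A3 is a hydroquinone that oxidises readily to the 5,8-quinone, and both A4 and A5 need multistep syntheses of their own.
- Comparison: the chosen plan has nothing as direct for the C3 methoxyl, but it has a key step with close precedent and components (6 and 9) made by routine aromatic chemistry.

**Alternative 3:** Ring B is made last by cycloaddition. The cuts are C1'–C2' and C5'–C6': the bis(silyloxy)diene A7 adds across the alkyne of the 2-ethynylchromone A8, and loss of methanol aromatises to A6.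
- Merits: the 2',4'-dihydroxy-5'-methoxy pattern follows from the diene with the expected polarity match. The two ring B hydroxyls arrive free and the C3 methoxyl is already present, so only one hydrogenolysis of the two ring A benzyl ethers would remain. This is the shortest endgame of all the plans.
- Weak points: the key step is spent on the easiest ring. Ring B is available in two steps from a catalogue aldehyde, whereas A8 still contains the fully substituted ring A and the 3-methoxychromone, the real difficulty, and needs a long linear synthesis. The alkyne is only vinylogously activated, so open-chain Mukaiyama–Michael addition at the alkyne terminus or at C2 can compete with ring closure.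
- Comparison: the chosen plan addresses ring A and ring C in one convergent operation and accepts a three-step C3 oxygenation in exchange.

Key step: step 7

Assumption: 1,3,5-tris(benzyloxy)benzene and 2,4-dihydroxy-5-methoxybenzaldehyde are bought, and the iodophloroglucinol enters the carbonylation as its triacetate because the free iodotriol can tautomerise and lose iodine.

## Route

Step 1
Reactants: 1 1,3,5-tris(benzyloxy)benzene
Product: 2 1,3,5-tris(benzyloxy)-2,4-dibromobenzene
Conditions: NBS (2.05 equiv), MeCN/CH2Cl2, −20 to 0 °C, dark
Reagents that add atoms: N-bromosuccinimide, O=C1CCC(=O)N1Br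
Why: Electrophilic aromatic bromination of a phloroglucinol triether; the three ring positions are equivalent and each bromine lowers the reactivity of the ring, so two equivalents in a polar solvent without light should stop at the 2,4-dibromide and leave the benzylic positions alone.

Step 2
Reactants: 2 1,3,5-tris(benzyloxy)-2,4-dibromobenzene
Product: 3 1,3,5-tris(benzyloxy)-2,4-dimethoxybenzene
Conditions: NaOMe (excess, 25% in MeOH), CuI (0.3 equiv), DMF, 110 °C
Reagents that add atoms: sodium methoxide, [Na+].[O-]C
Why: Ullmann-type copper-catalysed methoxylation of aryl bromides, a standard conversion of bromoarenes into anisoles; benzyl ethers are inert to methoxide, so both bromines should be exchanged.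

Step 3
Reactants: 3 1,3,5-tris(benzyloxy)-2,4-dimethoxybenzene
Product: 4 2,4-dimethoxybenzene-1,3,5-triol
Conditions: H2 (1 atm), Pd/C (10 wt %), EtOAc/MeOH, rt; filtered under argon and used at once
Reagents that add atoms: none
Why: Catalytic hydrogenolysis of aryl benzyl ethers; the methyl ethers are untouched, and the electron-rich triol is not stored.

Step 4
Reactants: 4 2,4-dimethoxybenzene-1,3,5-triol
Product: 6 2-iodo-4,6-dimethoxybenzene-1,3,5-triyl triacetate, via iodotriol 5 (not isolated)
Conditions: NIS (1.0 equiv), MeCN, −20 °C; then Ac2O, pyridine, DMAP (cat.), 0 °C to rt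
Reagents that add atoms: N-iodosuccinimide, O=C1CCC(=O)N1I; acetic anhydride, CC(=O)OC(C)=O
Why: Electrophilic iodination of a phloroglucinol at its only free carbon (ortho to two hydroxyls, para to the third), followed by exhaustive O-acetylation in the same flask so that the oxidation-prone iodotriol is never isolated; the triacetate can neither tautomerise nor release iodine.

Step 5
Reactants: 7 2,4-dihydroxy-5-methoxybenzaldehyde
Product: 8 2,4-bis(benzyloxy)-5-methoxybenzaldehyde
Conditions: BnBr (2.5 equiv), K2CO3, DMF, 60 °C
Reagents that add atoms: benzyl bromide, BrCc1ccccc1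
Why: Williamson ether synthesis; warm DMF is enough to alkylate the hydrogen-bonded 2-hydroxyl as well as the 4-hydroxyl.

Step 6
Reactants: 8 2,4-bis(benzyloxy)-5-methoxybenzaldehyde
Product: 9 1,5-bis(benzyloxy)-2-ethynyl-4-methoxybenzene
Conditions: dimethyl (1-diazo-2-oxopropyl)phosphonate, K2CO3, MeOH/THF, 0 °C to rt
Reagents that add atoms: dimethyl (1-diazo-2-oxopropyl)phosphonate, COP(=O)(OC)C(=[N+]=[N-])C(C)=O
Why: Seyferth–Gilbert homologation in its Ohira–Bestmann form; methanolysis of the reagent releases the diazomethylphosphonate anion, which converts the aryl aldehyde into the terminal alkyne through an alkylidene carbene and 1,2-hydrogen shift, under conditions that do not affect benzyl ethers.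

Step 7
Reactants: 6 2-iodo-4,6-dimethoxybenzene-1,3,5-triyl triacetate; 9 1,5-bis(benzyloxy)-2-ethynyl-4-methoxybenzene; 10 carbon monoxide
Product: 13 2-[2,4-bis(benzyloxy)-5-methoxyphenyl]-5,7-dihydroxy-6,8-dimethoxy-4H-chromen-4-one, via triacetoxy ynone 11 (not isolated), via trihydroxy ynone 12 (not isolated)
Conditions: PdCl2(PPh3)2 (5 mol %), dppp (5 mol %), thiourea (5 mol %), CO (1 atm), Et2NH (excess), DBU, DMF, 40 to 50 °C; dilute HCl work-up
Reagents that add atoms: none
Why: PdCl2(PPh3)2 is reduced in the flask to zerovalent palladium, which inserts into the C–I bond of 6 (helped by the three acetoxy groups, which make the ring less electron-rich than a free iodophenol); CO insertion gives the aroylpalladium iodide, the amine-activated alkyne 9 is transferred to palladium, and reductive elimination forms C4a–C4 and C4–C3 in ynone 11. Excess Et2NH then aminolyses the activated aryl acetates to give 12, adds reversibly to the β-carbon of the ynone, and a phenol oxygen displaces the amine by addition–elimination, forming O1–C2 and closing ring C in what is overall a 6-endo-dig oxa-Michael closure. The closest known reaction type is the palladium-catalysed carbonylative annulation of 2-iodophenols or their acetates with terminal arylacetylenes to flavones under one atmosphere of CO with a secondary amine. No stereocentre is formed. Three selectivities are needed: CO insertion before alkynyl transfer (favoured by the copper-free system, CO saturation and an electron-rich, doubly ortho-substituted arylpalladium that inserts CO quickly); 6-endo rather than 5-exo closure (secured by the secondary amine, whose adduct can be attacked only at the β-carbon, so no aurone should form); and regiochemistry on ring A (secured by the substrate, since one carbon bears iodine and the two oxygens beside it are equivalent by symmetry, so only one flavone is possible). Should an acetate be cleaved before oxidative addition, the iodophenol so formed is still a competent substrate for the same annulation.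

Step 8
Reactants: 13 2-[2,4-bis(benzyloxy)-5-methoxyphenyl]-5,7-dihydroxy-6,8-dimethoxy-4H-chromen-4-one
Product: 14 5,7-bis(benzyloxy)-2-[2,4-bis(benzyloxy)-5-methoxyphenyl]-6,8-dimethoxy-4H-chromen-4-one
Conditions: BnBr (3 equiv), K2CO3, Bu4NI (cat.), DMF, 70 °C
Reagents that add atoms: benzyl bromide, BrCc1ccccc1
Why: Williamson ether synthesis; heat and excess halide are used for the chelated 5-hydroxyl, and C-benzylation is impossible because ring A has no free carbon.

Step 9
Reactants: 14 5,7-bis(benzyloxy)-2-[2,4-bis(benzyloxy)-5-methoxyphenyl]-6,8-dimethoxy-4H-chromen-4-one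
Product: 17 5,7-bis(benzyloxy)-2-[2,4-bis(benzyloxy)-5-methoxyphenyl]-3-hydroxy-6,8-dimethoxy-4H-chromen-4-one, via 3-lithioflavone 15 (not isolated), via lithium aryltrimethoxyborate 16 (not isolated)
Conditions: LiN(iPr)2 (LDA, 1.5 equiv), THF, −78 °C; B(OMe)3, −78 to 0 °C; then AcOH, 30% H2O2, 0 °C to rt
Reagents that add atoms: hydrogen peroxide, OO
Why: Carbonyl-directed C3 lithiation of a flavone with a lithium amide, borylation with trimethyl borate and oxidative C–B to C–O exchange, the known lithiation–borylation–oxidation route from flavones to flavonols; aryl benzyl and methyl ethers should be inert to the amide base at −78 °C.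

Step 10
Reactants: 17 5,7-bis(benzyloxy)-2-[2,4-bis(benzyloxy)-5-methoxyphenyl]-3-hydroxy-6,8-dimethoxy-4H-chromen-4-one
Product: 18 5,7-bis(benzyloxy)-2-[2,4-bis(benzyloxy)-5-methoxyphenyl]-3,6,8-trimethoxy-4H-chromen-4-one
Conditions: MeI, K2CO3, acetone, reflux
Reagents that add atoms: iodomethane, CI
Why: Williamson O-methylation of the flavonol hydroxyl, the only free hydroxyl in the molecule.

Step 11
Reactants: 18 5,7-bis(benzyloxy)-2-[2,4-bis(benzyloxy)-5-methoxyphenyl]-3,6,8-trimethoxy-4H-chromen-4-one
Product: 19 5,7,2',4'-tetrahydroxy-3,6,8,5'-tetramethoxyflavone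
Conditions: H2 (1 atm), Pd/C (10 wt %), EtOAc/MeOH, rt
Reagents that add atoms: none
Why: Hydrogenolysis of four aryl benzyl ethers; at one atmosphere the tetrasubstituted C2=C3 bond of a 3-methoxyflavone and the aryl methyl ethers should not be reduced.

## Compound list

1 | 1,3,5-tris(benzyloxy)benzene | c1ccc(COc2cc(OCc3ccccc3)cc(OCc3ccccc3)c2)cc1 | starting material
2 | 1,3,5-tris(benzyloxy)-2,4-dibromobenzene | Brc1c(OCc2ccccc2)cc(OCc2ccccc2)c(Br)c1OCc1ccccc1 | intermediate
3 | 1,3,5-tris(benzyloxy)-2,4-dimethoxybenzene | COc1c(OCc2ccccc2)cc(OCc2ccccc2)c(OC)c1OCc1ccccc1 | intermediate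
4 | 2,4-dimethoxybenzene-1,3,5-triol | COc1c(O)cc(O)c(OC)c1O | intermediate
5 | 2-iodo-4,6-dimethoxybenzene-1,3,5-triol (formed and acetylated in the flask of step 4) | COc1c(O)c(I)c(O)c(OC)c1O | intermediate
6 | 2-iodo-4,6-dimethoxybenzene-1,3,5-triyl triacetate | COc1c(OC(C)=O)c(I)c(OC(C)=O)c(OC)c1OC(C)=O | intermediate
7 | 2,4-dihydroxy-5-methoxybenzaldehyde | COc1cc(C=O)c(O)cc1O | starting material
8 | 2,4-bis(benzyloxy)-5-methoxybenzaldehyde | COc1cc(C=O)c(OCc2ccccc2)cc1OCc1ccccc1 | intermediate
9 | 1,5-bis(benzyloxy)-2-ethynyl-4-methoxybenzene | C#Cc1cc(OC)c(OCc2ccccc2)cc1OCc1ccccc1 | intermediate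
10 | carbon monoxide | [C-]#[O+] | starting material
11 | 2-{3-[2,4-bis(benzyloxy)-5-methoxyphenyl]prop-2-ynoyl}-4,6-dimethoxybenzene-1,3,5-triyl triacetate (formed in the flask of step 7) | COc1cc(C#CC(=O)c2c(OC(C)=O)c(OC)c(OC(C)=O)c(OC)c2OC(C)=O)c(OCc2ccccc2)cc1OCc1ccccc1 | intermediate
12 | 3-[2,4-bis(benzyloxy)-5-methoxyphenyl]-1-(2,4,6-trihydroxy-3,5-dimethoxyphenyl)prop-2-yn-1-one (formed in the flask of step 7) | COc1cc(C#CC(=O)c2c(O)c(OC)c(O)c(OC)c2O)c(OCc2ccccc2)cc1OCc1ccccc1 | intermediate
13 | 2-[2,4-bis(benzyloxy)-5-methoxyphenyl]-5,7-dihydroxy-6,8-dimethoxy-4H-chromen-4-one | COc1cc(-c2cc(=O)c3c(O)c(OC)c(O)c(OC)c3o2)c(OCc2ccccc2)cc1OCc1ccccc1 | intermediate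
14 | 5,7-bis(benzyloxy)-2-[2,4-bis(benzyloxy)-5-methoxyphenyl]-6,8-dimethoxy-4H-chromen-4-one | COc1cc(-c2cc(=O)c3c(OCc4ccccc4)c(OC)c(OCc4ccccc4)c(OC)c3o2)c(OCc2ccccc2)cc1OCc1ccccc1 | intermediate
15 | 3-lithio derivative of 14, lithium at C3 of the chromenone (formed in the flask of step 9) | [Li]c1c(-c2cc(OC)c(OCc3ccccc3)cc2OCc2ccccc2)oc2c(OC)c(OCc3ccccc3)c(OC)c(OCc3ccccc3)c2c1=O | intermediate
16 | lithium trimethoxyborate of 14, boron at C3 of the chromenone (formed in the flask of step 9) | [Li+].CO[B-](OC)(OC)c1c(-c2cc(OC)c(OCc3ccccc3)cc2OCc2ccccc2)oc2c(OC)c(OCc3ccccc3)c(OC)c(OCc3ccccc3)c2c1=O | intermediate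
17 | 5,7-bis(benzyloxy)-2-[2,4-bis(benzyloxy)-5-methoxyphenyl]-3-hydroxy-6,8-dimethoxy-4H-chromen-4-one | COc1cc(-c2oc3c(OC)c(OCc4ccccc4)c(OC)c(OCc4ccccc4)c3c(=O)c2O)c(OCc2ccccc2)cc1OCc1ccccc1 | intermediate
18 | 5,7-bis(benzyloxy)-2-[2,4-bis(benzyloxy)-5-methoxyphenyl]-3,6,8-trimethoxy-4H-chromen-4-one | COc1cc(-c2oc3c(OC)c(OCc4ccccc4)c(OC)c(OCc4ccccc4)c3c(=O)c2OC)c(OCc2ccccc2)cc1OCc1ccccc1 | intermediate
19 | 5,7,2',4'-tetrahydroxy-3,6,8,5'-tetramethoxyflavone, i.e. 2-(2,4-dihydroxy-5-methoxyphenyl)-5,7-dihydroxy-3,6,8-trimethoxy-4H-chromen-4-one | COc1cc(-c2oc3c(OC)c(O)c(OC)c(O)c3c(=O)c2OC)c(O)cc1O | target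

## Step count and risks

Total step count: 11. Longest linear sequence: 9 steps (steps 1 to 4, then 7 to 11); the ring B alkyne adds a two-step branch (steps 5 and 6).

**Step 7 (key step).**
- What may go wrong: alkynyl transfer may outrun CO insertion at the hindered arylpalladium, giving the non-carbonylative coupling and then a benzofuran. Et2NH may capture the aroylpalladium as an amide. Early loss of the acetates may slow oxidative addition and open reductive loss of iodine.
- Fallback (no carbonylation; C4 comes from a formyl carbon): it sets out from 3 and 9 and comes back at 14, bypassing steps 7 and 8. Vilsmeier–Haack formylation of 3 (POCl3, DMF) at its only free carbon gives 2,4,6-tris(benzyloxy)-3,5-dimethoxybenzaldehyde F1. Addition of the lithium acetylide of 9 (n-BuLi, THF, −78 °C) gives racemic 3-[2,4-bis(benzyloxy)-5-methoxyphenyl]-1-[2,4,6-tris(benzyloxy)-3,5-dimethoxyphenyl]prop-2-yn-1-ol F2. Oxidation with MnO2 gives 3-[2,4-bis(benzyloxy)-5-methoxyphenyl]-1-[2,4,6-tris(benzyloxy)-3,5-dimethoxyphenyl]prop-2-yn-1-one F3. Chelation-controlled removal of one of the two equivalent benzyl groups ortho to the carbonyl with MgBr2·OEt2 gives 1-[2,4-bis(benzyloxy)-6-hydroxy-3,5-dimethoxyphenyl]-3-[2,4-bis(benzyloxy)-5-methoxyphenyl]prop-2-yn-1-one F4. Et2NH in ethanol then closes ring C 6-endo to 14.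

**Step 2.**
- What may go wrong: reductive loss of bromine at the doubly ortho-substituted positions, or exchange stopping after the first bromine, because both sites are hindered and the ring is electron-rich.
- Fallback (C–O bonds made through boron instead of copper): it sets out from 2 and comes back at 3. Bromine–lithium exchange on 2 (n-BuLi, −78 °C), B(OMe)3 and H2O2 give 2,4,6-tris(benzyloxy)-3-bromophenol F5. Methylation (MeI, K2CO3) gives 1,3,5-tris(benzyloxy)-2-bromo-4-methoxybenzene F6. A second exchange, borylation and oxidation give 2,4,6-tris(benzyloxy)-3-methoxyphenol F7, and a second methylation gives 3.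

**Step 4.**
- What may go wrong: oxidation of the very electron-rich triol by the iodinating agent, or loss of iodine from the free iodotriol through its keto tautomer before acetylation is complete.
- Fallback (iodine introduced while the phenols are still protected): it sets out from 3 and comes back at 6. Iodination of 3 (NIS, cat. CF3CO2H, MeCN) at the only free carbon gives 1,3,5-tris(benzyloxy)-2-iodo-4,6-dimethoxybenzene F8. BCl3 with pentamethylbenzene in CH2Cl2 at −78 °C removes the benzyl groups without touching the C–I bond, and the crude iodotriol 5 is acetylated at once (Ac2O, pyridine) to 6.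

**Step 9.**
- What may go wrong: deprotonation at a benzylic ether position with rearrangement, addition of the amide to the chromone, or incomplete borylation of the hindered 3-lithio species.
- Fallback (oxygen delivered electrophilically to the C2=C3 bond): it sets out from 14 and comes back at 17. Epoxidation with dimethyldioxirane in acetone/CH2Cl2 at 0 °C gives the racemic cis-2,3-epoxide of 14, 5,7-bis(benzyloxy)-2-[2,4-bis(benzyloxy)-5-methoxyphenyl]-2,3-epoxy-6,8-dimethoxy-2,3-dihydro-4H-chromen-4-one F9. Catalytic p-toluenesulfonic acid opens and isomerises it to flavonol 17.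

## Further compounds

F1 | step 7 | 2,4,6-tris(benzyloxy)-3,5-dimethoxybenzaldehyde | COc1c(OCc2ccccc2)c(C=O)c(OCc2ccccc2)c(OC)c1OCc1ccccc1
F2 | step 7 | 3-[2,4-bis(benzyloxy)-5-methoxyphenyl]-1-[2,4,6-tris(benzyloxy)-3,5-dimethoxyphenyl]prop-2-yn-1-ol (racemic) | COc1cc(C#CC(O)c2c(OCc3ccccc3)c(OC)c(OCc3ccccc3)c(OC)c2OCc2ccccc2)c(OCc2ccccc2)cc1OCc1ccccc1
F3 | step 7 | 3-[2,4-bis(benzyloxy)-5-methoxyphenyl]-1-[2,4,6-tris(benzyloxy)-3,5-dimethoxyphenyl]prop-2-yn-1-one | COc1cc(C#CC(=O)c2c(OCc3ccccc3)c(OC)c(OCc3ccccc3)c(OC)c2OCc2ccccc2)c(OCc2ccccc2)cc1OCc1ccccc1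
F4 | step 7 | 1-[2,4-bis(benzyloxy)-6-hydroxy-3,5-dimethoxyphenyl]-3-[2,4-bis(benzyloxy)-5-methoxyphenyl]prop-2-yn-1-one | COc1cc(C#CC(=O)c2c(O)c(OC)c(OCc3ccccc3)c(OC)c2OCc2ccccc2)c(OCc2ccccc2)cc1OCc1ccccc1
F5 | step 2 | 2,4,6-tris(benzyloxy)-3-bromophenol | Oc1c(OCc2ccccc2)cc(OCc2ccccc2)c(Br)c1OCc1ccccc1
F6 | step 2 | 1,3,5-tris(benzyloxy)-2-bromo-4-methoxybenzene | COc1c(OCc2ccccc2)cc(OCc2ccccc2)c(Br)c1OCc1ccccc1
F7 | step 2 | 2,4,6-tris(benzyloxy)-3-methoxyphenol | COc1c(OCc2ccccc2)cc(OCc2ccccc2)c(O)c1OCc1ccccc1
F8 | step 4 | 1,3,5-tris(benzyloxy)-2-iodo-4,6-dimethoxybenzene | COc1c(OCc2ccccc2)c(I)c(OCc2ccccc2)c(OC)c1OCc1ccccc1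
F9 | step 9 | 5,7-bis(benzyloxy)-2-[2,4-bis(benzyloxy)-5-methoxyphenyl]-2,3-epoxy-6,8-dimethoxy-2,3-dihydro-4H-chromen-4-one (racemic, cis ring fusion, one enantiomer drawn) | O=C1[C@@H]2O[C@]2(c2cc(OC)c(OCc3ccccc3)cc2OCc2ccccc2)Oc2c(OC)c(OCc3ccccc3)c(OC)c(OCc3ccccc3)c21
A1 | alternative 1 | 2-methoxy-1-(2,4,6-trihydroxy-3,5-dimethoxyphenyl)ethan-1-one | COCC(=O)c1c(O)c(OC)c(O)c(OC)c1O
A2 | alternative 1 | methyl 2,4,8-trimethoxy-3,5,7-trioxooctanoate (enolisable mixture of diastereomers) | COCC(=O)CC(=O)C(OC)C(=O)C(OC)C(=O)OC
A3 | alternative 2 | 7-(benzyloxy)-2-[2,4-bis(benzyloxy)-5-methoxyphenyl]-5,8-dihydroxy-3,6-dimethoxy-4H-chromen-4-one | COc1cc(-c2oc3c(O)c(OCc4ccccc4)c(OC)c(O)c3c(=O)c2OC)c(OCc2ccccc2)cc1OCc1ccccc1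
A4 | alternative 2 | 4-(benzyloxy)-3-methoxy-5-(phenylsulfonyl)furan-2(5H)-one (racemic) | COC1=C(OCc2ccccc2)C(S(=O)(=O)c2ccccc2)OC1=O
A5 | alternative 2 | 2-[2,4-bis(benzyloxy)-5-methoxyphenyl]-3-methoxy-4H-pyran-4-one | COc1cc(-c2occc(=O)c2OC)c(OCc2ccccc2)cc1OCc1ccccc1
A6 | alternative 3 | 5,7-bis(benzyloxy)-2-(2,4-dihydroxy-5-methoxyphenyl)-3,6,8-trimethoxy-4H-chromen-4-one | COc1cc(-c2oc3c(OC)c(OCc4ccccc4)c(OC)c(OCc4ccccc4)c3c(=O)c2OC)c(O)cc1O
A7 | alternative 3 | 1,4-dimethoxy-1,3-bis(trimethylsilyloxy)buta-1,3-diene (double-bond geometry not defined) | COC=C(O[Si](C)(C)C)C=C(OC)O[Si](C)(C)C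
A8 | alternative 3 | 5,7-bis(benzyloxy)-2-ethynyl-3,6,8-trimethoxy-4H-chromen-4-one | C#Cc1oc2c(OC)c(OCc3ccccc3)c(OC)c(OCc3ccccc3)c2c(=O)c1OC
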